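**Retrosynthetic overview**
- Target ⇐ one Lewis-acid dealkylation of a fully O-alkylated flavone (two isopropyl ethers on ring B and the chelated 5-methyl ether).
- Flavone C2–C1' bond ⇐ new Pd-catalysed C2–H arylation of 3,5,6,7,8-pentamethoxychromone with 5-bromo-1,3-diisopropoxy-2-methoxybenzene.
- Chromone (ring C, the only ring that is formed; closed before the fragment union) ⇐ amide-acetal annulation of a 2-hydroxyaryl methoxymethyl ketone ⇐ pentamethoxybenzene (lithiation, Weinreb acylation, mono-demethylation) ⇐ 1,2,3,5-tetramethoxybenzene (lithiation, oxidation, methylation).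
- Aryl bromide (ring B) ⇐ 2-methoxyresorcinol by O-isopropylation, Ir-catalysed meta C–H borylation and bromodeboronation.
- Rings A and B are bought as benzenes; order: ring A oxygenation, ring C closure, ring B attachment, deprotection.

Assumption: the target has no stereocentre and no stereogenic double bond, so "single enantiomer" is taken as the one achiral constitution drawn and no stereocontrol is needed.

Commercial starting materials: 1, 6 and 14.

**Route**

Step 1
Reactants: 1 1,2,3,5-tetramethoxybenzene
Product: 4 2,3,4,6-tetramethoxyphenol, via (2,3,4,6-tetramethoxyphenyl)lithium 2 (not isolated), via lithium trimethoxy(2,3,4,6-tetramethoxyphenyl)borate 3 (not isolated)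
Conditions: n-BuLi, THF, 0 °C → rt; B(OMe)3, −78 °C → rt; AcOH, 30% aq H2O2, 0 °C → rt
Reagents that add atoms: hydrogen peroxide, OO
Why: Each ring hydrogen of 1 lies between two methoxy groups, so directed ortho-lithiation gives a single aryllithium, and its borate is oxidised at the ipso carbon to the phenol (directed ortho-metalation, then peroxide oxidation of an arylboron compound); no stereocentre.

Step 2
Reactants: 4 2,3,4,6-tetramethoxyphenol
Product: 5 pentamethoxybenzene
Conditions: MeI, K2CO3, acetone, reflux, under N2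
Reagents that add atoms: iodomethane, CI
Why: Williamson O-methylation of the only free hydroxyl; no other reactive group is present.

Step 3
Reactants: 5 pentamethoxybenzene; 6 N,2-dimethoxy-N-methylacetamide
Product: 9 2-methoxy-1-(2,3,4,5,6-pentamethoxyphenyl)ethan-1-one, via (2,3,4,5,6-pentamethoxyphenyl)lithium 7 (not isolated), via lithium 2-methoxy-1-[methoxy(methyl)amino]-1-(2,3,4,5,6-pentamethoxyphenyl)ethan-1-olate 8 (not isolated)
Conditions: n-BuLi, TMEDA, THF, 0 °C; then 6, −78 → 0 °C; 1 M HCl work-up
Reagents that add atoms: none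
Why: The single ring hydrogen of 5, flanked by two methoxy groups, is lithiated, and the aryllithium adds only once to the Weinreb amide because the chelated tetrahedral adduct survives until work-up (directed ortho-metalation, Weinreb ketone synthesis).

Step 4
Reactants: 9 2-methoxy-1-(2,3,4,5,6-pentamethoxyphenyl)ethan-1-one
Product: 11 1-(2-hydroxy-3,4,5,6-tetramethoxyphenyl)-2-methoxyethan-1-one, via dichloro[2-(methoxyacetyl)-3,4,5,6-tetramethoxyphenoxy]borane 10 (not isolated)
Conditions: BCl3 (1.1 equiv), CH2Cl2, −78 → 0 °C; then ice-water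
Reagents that add atoms: none
Why: BCl3 bound to the ketone oxygen cleaves only a methoxy group ortho to the carbonyl through a six-membered chelate; the two ortho groups are equivalent and the boron chelate formed blocks a second cleavage (chelation-controlled Lewis-acid demethylation).

Step 5
Reactants: 11 1-(2-hydroxy-3,4,5,6-tetramethoxyphenyl)-2-methoxyethan-1-one
Product: 13 3,5,6,7,8-pentamethoxy-4H-chromen-4-one, via (Z)-3-(dimethylamino)-1-(2-hydroxy-3,4,5,6-tetramethoxyphenyl)-2-methoxyprop-2-en-1-one 12 (not isolated)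
Conditions: Me2NCH(OMe)2 (3 equiv), toluene, 100 °C; then AcOH, 80 °C
Reagents that add atoms: N,N-dimethylformamide dimethyl acetal, CN(C)C(OC)OC
Why: The amide acetal condenses at the activated CH2(OMe) group to an enaminone, and the ortho-phenol adds to it and expels dimethylamine to close the pyranone ring (enaminone route to 3-substituted chromones, as used for isoflavones from deoxybenzoins); the enaminone geometry is lost on cyclisation.

Step 6
Reactants: 14 2-methoxybenzene-1,3-diol (2-methoxyresorcinol)
Product: 15 1,3-diisopropoxy-2-methoxybenzene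
Conditions: 2-bromopropane (3 equiv), K2CO3, DMF, 70 °C
Reagents that add atoms: 2-bromopropane, CC(C)Br
Why: Williamson O-alkylation of both phenols; isopropyl ethers carry no aromatic C–H and survive steps 7–9.

Step 7
Reactants: 15 1,3-diisopropoxy-2-methoxybenzene
Product: 16 2-(3,5-diisopropoxy-4-methoxyphenyl)-4,4,5,5-tetramethyl-1,3,2-dioxaborolane
Conditions: [Ir(OMe)(cod)]2 (1.5 mol %), 4,4'-di-tert-butyl-2,2'-bipyridine (3 mol %), B2pin2 (1.0 equiv), THF, 80 °C
Reagents that add atoms: bis(pinacolato)diboron, CC1(C)OB(OC1(C)C)B1OC(C)(C)C(C)(C)O1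
Why: Iridium-catalysed aromatic C–H borylation is sterically controlled and takes C5, the only ring C–H without an ortho substituent, which electrophilic substitution cannot reach.

Step 8
Reactants: 16 2-(3,5-diisopropoxy-4-methoxyphenyl)-4,4,5,5-tetramethyl-1,3,2-dioxaborolane
Product: 17 5-bromo-1,3-diisopropoxy-2-methoxybenzene
Conditions: CuBr2 (3 equiv), MeOH/H2O 1:1, 80 °C
Reagents that add atoms: CuBr2, Br[Cu]Br
Why: Copper-mediated bromodeboronation replaces boron by bromine at the ipso carbon, keeping the meta regiochemistry set in step 7 (halodeboronation of an arylboronate).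

Step 9
Reactants: 13 3,5,6,7,8-pentamethoxy-4H-chromen-4-one; 17 5-bromo-1,3-diisopropoxy-2-methoxybenzene (1.3 equiv)
Product: 18 2-(3,5-diisopropoxy-4-methoxyphenyl)-3,5,6,7,8-pentamethoxy-4H-chromen-4-one
Conditions: Pd(OAc)2 (5 mol %), PCy3·HBF4 (10 mol %), PivOH (30 mol %), K2CO3 (2.5 equiv), toluene, 110 °C, Ar
Reagents that add atoms: none
Why: Proposed new method: palladium-catalysed, pivalate-assisted C2–H arylation of a 3-alkoxychromone with an aryl bromide; 17 adds oxidatively to zerovalent palladium, bromide is exchanged for pivalate on the divalent arylpalladium species, the pivalate removes H-2 in a concerted metalation–deprotonation as the Pd–C2 bond forms, and reductive elimination makes the C2–C1' bond and returns zerovalent palladium; C2–H is the only sp2 C–H of 13 and is acidified by O1, by the 3-methoxy group and by conjugation with the C4 carbonyl (hindered amide bases remove the same hydrogen), and because C3 is blocked a competing Heck-type carbopalladation (aryl to C2, palladium enolate at C3, base-assisted loss of H-2) gives the same product; no stereocentre is formed; the closest known reaction type is carboxylate-assisted palladium direct arylation of benzofurans, azoles and other acidic heteroarene C–H bonds with aryl bromides, applied here to the C2–H bond of a 3-alkoxychromone, for which it has not been shown.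

Step 10
Reactants: 18 2-(3,5-diisopropoxy-4-methoxyphenyl)-3,5,6,7,8-pentamethoxy-4H-chromen-4-one
Product: 20 5,3',5'-trihydroxy-3,6,7,8,4'-pentamethoxyflavone, via 5,3',5'-tris(dichloroboryloxy)-3,6,7,8,4'-pentamethoxyflavone 19 (not isolated)
Conditions: BCl3 (6 equiv), CH2Cl2, −78 → 0 °C; then ice-water, 1 M HCl, rt
Reagents that add atoms: none
Why: BCl3 cleaves secondary alkyl aryl ethers much faster than methyl aryl ethers and removes the 5-methyl group through the peri-carbonyl six-membered chelate, so only the two isopropyl groups and the 5-methyl group are lost while the 3-, 6-, 7-, 8- and 4'-methoxy groups stay (Lewis-acid dealkylation with chelation-controlled demethylation); the product is achiral.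

**Compound list**
1 | 1,2,3,5-tetramethoxybenzene | COc1cc(OC)c(OC)c(OC)c1 | starting material
2 | (2,3,4,6-tetramethoxyphenyl)lithium | [Li]c1c(OC)cc(OC)c(OC)c1OC | intermediate (not isolated)
3 | lithium trimethoxy(2,3,4,6-tetramethoxyphenyl)borate | [Li+].CO[B-](OC)(OC)c1c(OC)cc(OC)c(OC)c1OC | intermediate (not isolated)
4 | 2,3,4,6-tetramethoxyphenol | Oc1c(OC)cc(OC)c(OC)c1OC | intermediate
5 | pentamethoxybenzene | COc1cc(OC)c(OC)c(OC)c1OC | intermediate
6 | N,2-dimethoxy-N-methylacetamide | COCC(=O)N(C)OC | starting material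
7 | (2,3,4,5,6-pentamethoxyphenyl)lithium | [Li]c1c(OC)c(OC)c(OC)c(OC)c1OC | intermediate (not isolated)
8 | lithium 2-methoxy-1-[methoxy(methyl)amino]-1-(2,3,4,5,6-pentamethoxyphenyl)ethan-1-olate (racemic, collapses on work-up) | [Li+].[O-]C(COC)(N(C)OC)c1c(OC)c(OC)c(OC)c(OC)c1OC | intermediate (not isolated)
9 | 2-methoxy-1-(2,3,4,5,6-pentamethoxyphenyl)ethan-1-one | COCC(=O)c1c(OC)c(OC)c(OC)c(OC)c1OC | intermediate
10 | dichloro[2-(methoxyacetyl)-3,4,5,6-tetramethoxyphenoxy]borane | COCC(=O)c1c(OB(Cl)Cl)c(OC)c(OC)c(OC)c1OC | intermediate (not isolated)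
11 | 1-(2-hydroxy-3,4,5,6-tetramethoxyphenyl)-2-methoxyethan-1-one | COCC(=O)c1c(O)c(OC)c(OC)c(OC)c1OC | intermediate
12 | (Z)-3-(dimethylamino)-1-(2-hydroxy-3,4,5,6-tetramethoxyphenyl)-2-methoxyprop-2-en-1-one | CN(C)/C=C(\OC)C(=O)c1c(O)c(OC)c(OC)c(OC)c1OC | intermediate (not isolated)
13 | 3,5,6,7,8-pentamethoxy-4H-chromen-4-one | COc1coc2c(OC)c(OC)c(OC)c(OC)c2c1=O | intermediate
14 | 2-methoxybenzene-1,3-diol | COc1c(O)cccc1O | starting material
15 | 1,3-diisopropoxy-2-methoxybenzene | COc1c(OC(C)C)cccc1OC(C)C | intermediate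
16 | 2-(3,5-diisopropoxy-4-methoxyphenyl)-4,4,5,5-tetramethyl-1,3,2-dioxaborolane | COc1c(OC(C)C)cc(B2OC(C)(C)C(C)(C)O2)cc1OC(C)C | intermediate
17 | 5-bromo-1,3-diisopropoxy-2-methoxybenzene | COc1c(OC(C)C)cc(Br)cc1OC(C)C | intermediate
18 | 2-(3,5-diisopropoxy-4-methoxyphenyl)-3,5,6,7,8-pentamethoxy-4H-chromen-4-one | COc1c(OC(C)C)cc(-c2oc3c(OC)c(OC)c(OC)c(OC)c3c(=O)c2OC)cc1OC(C)C | intermediate
19 | 5,3',5'-tris(dichloroboryloxy)-3,6,7,8,4'-pentamethoxyflavone | COc1c(OB(Cl)Cl)cc(-c2oc3c(OC)c(OC)c(OC)c(OB(Cl)Cl)c3c(=O)c2OC)cc1OB(Cl)Cl | intermediate (not isolated)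
20 | 5,3',5'-trihydroxy-3,6,7,8,4'-pentamethoxyflavone | COc1c(O)cc(-c2oc3c(OC)c(OC)c(OC)c(O)c3c(=O)c2OC)cc1O | target

**Totals and risks**

Total step count: 10 (steps 1–5 for the chromone, steps 6–8 for the aryl bromide, steps 9–10 for union and deprotection).
Longest linear sequence: 7 steps (1, 2, 3, 4, 5, 9, 10).

The three steps most likely to fail:

Step 9 (the proposed new C2–H arylation). The C–H acidity of 13 may be too low for turnover, or the chromone may be opened by base at 110 °C. The fallback uses known chemistry, sets out from 13 and comes back at 18. The only ring C–H of 13 is zincated with TMPZnCl·LiCl (1.2 equiv, THF, 25 °C) to give (3,5,6,7,8-pentamethoxy-4-oxo-4H-chromen-2-yl)zinc chloride F3. F3 is then cross-coupled with 17 (Pd(OAc)2 2 mol %, SPhos 4 mol %, THF, 50 °C) in a Negishi coupling to give 18. Amide-base zincation of chromones at C2 followed by Negishi arylation is an established way to make flavones, and here C3 is blocked so no regiochemical question arises.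

Step 10 (three ether cleavages in one operation with five methoxy groups to be kept). Over-demethylation at C3, C6 or C4', or incomplete loss of isopropyl, is possible. The fallback replaces the Lewis-acid global deprotection by hydrogenolysis plus one chelation-controlled demethylation; it sets out from 17 and 13 and comes back at 20. Bromide 17 is dealkylated on its own (BCl3, CH2Cl2, −78 → 0 °C) to 5-bromo-2-methoxybenzene-1,3-diol F4. This is benzylated (BnBr, K2CO3, DMF, rt) to 1,3-bis(benzyloxy)-5-bromo-2-methoxybenzene F5. F5 is coupled with 13 under the conditions of step 9 (or through F3) to give 2-[3,5-bis(benzyloxy)-4-methoxyphenyl]-3,5,6,7,8-pentamethoxy-4H-chromen-4-one F6. Hydrogenolysis (H2 1 atm, Pd/C, EtOAc/MeOH, rt) gives 2-(3,5-dihydroxy-4-methoxyphenyl)-3,5,6,7,8-pentamethoxy-4H-chromen-4-one F7. Anhydrous AlCl3 in MeCN (rt → 50 °C, then dilute HCl) then removes only the 5-methyl group through the peri-carbonyl chelate to give 20.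

Step 5 (annulation of a ketone flanked by two ortho substituents). The amide acetal may O-methylate the phenol or fail to condense. The fallback closes ring C after ring B is attached, by the classical 1,3-diketone route; it sets out from 11 and 17 and comes back at 18, so it bypasses steps 5 and 9. Bromide 17 is methoxycarbonylated (Pd(OAc)2, Xantphos, CO 1 atm, MeOH, Na2CO3, toluene, 80 °C) to methyl 3,5-diisopropoxy-4-methoxybenzoate F1. The dianion of 11 (LiN(SiMe3)2, 3 equiv, THF, −78 °C → rt) undergoes crossed Claisen condensation with F1 to give 1-(3,5-diisopropoxy-4-methoxyphenyl)-3-(2-hydroxy-3,4,5,6-tetramethoxyphenyl)-2-methoxypropane-1,3-dione F2 (racemic at the enolisable C2, a centre that is lost in the next operation). Cyclodehydration (catalytic H2SO4, AcOH, 90 °C) gives 18.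

**Further compounds**
F1 | step 5 | methyl 3,5-diisopropoxy-4-methoxybenzoate | COC(=O)c1cc(OC(C)C)c(OC)c(OC(C)C)c1
F2 | step 5 | 1-(3,5-diisopropoxy-4-methoxyphenyl)-3-(2-hydroxy-3,4,5,6-tetramethoxyphenyl)-2-methoxypropane-1,3-dione (racemic) | COC(C(=O)c1cc(OC(C)C)c(OC)c(OC(C)C)c1)C(=O)c1c(O)c(OC)c(OC)c(OC)c1OC
F3 | step 9 | (3,5,6,7,8-pentamethoxy-4-oxo-4H-chromen-2-yl)zinc chloride | COc1c([Zn]Cl)oc2c(OC)c(OC)c(OC)c(OC)c2c1=O
F4 | step 10 | 5-bromo-2-methoxybenzene-1,3-diol | COc1c(O)cc(Br)cc1O
F5 | step 10 | 1,3-bis(benzyloxy)-5-bromo-2-methoxybenzene | COc1c(OCc2ccccc2)cc(Br)cc1OCc1ccccc1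
F6 | step 10 | 2-[3,5-bis(benzyloxy)-4-methoxyphenyl]-3,5,6,7,8-pentamethoxy-4H-chromen-4-one | COc1c(OCc2ccccc2)cc(-c2oc3c(OC)c(OC)c(OC)c(OC)c3c(=O)c2OC)cc1OCc1ccccc1
F7 | step 10 | 2-(3,5-dihydroxy-4-methoxyphenyl)-3,5,6,7,8-pentamethoxy-4H-chromen-4-one | COc1c(O)cc(-c2oc3c(OC)c(OC)c(OC)c(OC)c3c(=O)c2OC)cc1O
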